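The α-methylene-γ-butyrolactone (ring B) is disconnected so that its whole O–C(=O) unit comes from carbon dioxide. The key step exploits two features: the alkene carbon C11, which can be an alkenyllithium, and the oxygenated neighbour C5 of the lactone carbinol C6, which lets C5–C6 be a terminal epoxide. Carboxylation forms C11–C12; the carboxylate then opens the epoxide 5-exo at C6 with inversion, which forms O–C6, closes ring B, sets C6 and frees the C5 hydroxyl. The precursor is an acyclic 2-iodoalkene with an epoxide and no lactone. The ten-membered ring A is closed last, at C1–C10, by a Nozaki–Hiyama–Kishi reaction.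

Key step: step 9

Numbering used throughout: ring A is C1 (CHOH), C2 (CH2), C3=C4 (C4 bears the methyl group C15), C5 (CHOAc), C6 (lactone CH–O), C7 (CH bearing C11), C8 (CH–O-angeloyl), C9 (CH2), C10 (bearing the exocyclic methylene C14). C11 (bearing the methylene C13) and C12 (C=O) complete ring B.

Assumption: the (4S,5S)-configured diazaborolidine controller of step 6 is taken to deliver the 2-bromoallyl group to the Si face of aldehyde 6; if its sense is the opposite, the (4R,5R)-controller is used with no other change.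

Step 1
Reactants: 1 diethyl (2S,3S)-oxirane-2,3-dicarboxylate
Product: 2 diethyl (2S,3R)-2-hydroxy-3-[1-(trimethylsilyl)ethenyl]butanedioate
Conditions: CH2=C(SiMe3)MgBr (from (1-bromoethenyl)trimethylsilane, Mg), CuI (10 mol%), THF, −78 → −40 °C; then H2O
Reagents that add atoms: [1-(trimethylsilyl)ethenyl]magnesium bromide, C=C([Mg]Br)[Si](C)(C)C
Why: Copper-catalysed SN2 opening of the C2-symmetric trans-epoxide (both carbons equivalent, so no regiochemical issue) by the alkenyl Grignard reagent forms the C7–C11 bond with inversion at C7 and leaves the C6–O bond untouched, which sets the anti C6/C7 pair.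

Step 2
Reactants: 2 diethyl (2S,3R)-2-hydroxy-3-[1-(trimethylsilyl)ethenyl]butanedioate
Product: 3 ethyl (2R,3S)-3,4-dihydroxy-2-[1-(trimethylsilyl)ethenyl]butanoate
Conditions: BH3·SMe2 (1.0 equiv), NaBH4 (5 mol%), THF, 0 → 23 °C; MeOH
Reagents that add atoms: none
Why: Hydroxyl-directed ester reduction: the C6 hydroxyl forms an alkoxyborane that delivers hydride only to the neighbouring α-hydroxy ester (C5), so the C8 ester and both stereocentres survive, and one equivalent of borane leaves none to hydroborate the alkenylsilane.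

Step 3
Reactants: 3 ethyl (2R,3S)-3,4-dihydroxy-2-[1-(trimethylsilyl)ethenyl]butanoate
Product: 5 ethyl (2R)-2-[(2S)-oxiran-2-yl]-3-(trimethylsilyl)but-3-enoate, via primary tosylate 4 (not isolated)
Conditions: TsCl, Et3N, Bu2SnO (2 mol%), CH2Cl2, 0 °C; then K2CO3, EtOH, 0 °C
Reagents that add atoms: 4-methylbenzenesulfonyl chloride, Cc1ccc(cc1)S(Cl)(=O)=O (its atoms are held by intermediate 4 only and leave again)
Why: Tin-catalysed sulfonylation marks the primary hydroxyl of the 1,2-diol and the C6 alkoxide then displaces the tosylate (intramolecular Williamson reaction, 3-exo-tet), so the C6–O bond and its configuration are kept in the epoxide.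

Step 4
Reactants: 5 ethyl (2R)-2-[(2S)-oxiran-2-yl]-3-(trimethylsilyl)but-3-enoate
Product: 6 (2R)-2-[(2S)-oxiran-2-yl]-3-(trimethylsilyl)but-3-enal
Conditions: i-Bu2AlH (1.1 equiv), CH2Cl2, −78 °C; aq. Rochelle salt
Reagents that add atoms: none
Why: Partial reduction of the ester stops at the aldehyde because the tetrahedral aluminium hemiacetal survives at −78 °C until work-up; the epoxide and the alkenylsilane are inert, and the crude aldehyde is used at once.

Step 5
Reactants: 7 2,3-dibromoprop-1-ene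
Product: 8 tributyl(2-bromoprop-2-en-1-yl)stannane
Conditions: Bu3SnCl, Zn, THF/sat. aq. NH4Cl, 23 °C
Reagents that add atoms: tributyltin chloride, CCCC[Sn](Cl)(CCCC)CCCC
Why: Barbier-type stannylation: zinc inserts into the allylic C–Br bond only and the allylzinc is captured by the tin chloride, the alkenyl bromide being inert.

Step 6
Reactants: 6 (2R)-2-[(2S)-oxiran-2-yl]-3-(trimethylsilyl)but-3-enal; 8 tributyl(2-bromoprop-2-en-1-yl)stannane
Product: 10 (3S,4S)-6-bromo-3-[(2S)-oxiran-2-yl]-2-(trimethylsilyl)hepta-1,6-dien-4-ol, via allylborane 9 (not isolated)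
Conditions: N,N'-[(1S,2S)-1,2-diphenylethane-1,2-diyl]bis(4-methylbenzenesulfonamide), BBr3, CH2Cl2, 0 → 23 °C; 8, 23 °C; then 6, −78 °C; pH 7 buffer
Reagents that add atoms: boron tribromide, BrB(Br)Br, and the bis-sulfonamide, Cc1ccc(cc1)S(=O)(=O)N[C@@H](c1ccccc1)[C@H](c1ccccc1)NS(=O)(=O)c1ccc(C)cc1 (their atoms are held by intermediate 9 only and leave on work-up)
Why: Enantioselective allylboration: tin–boron exchange gives the chiral 2-bromoallylborane 9, which adds to the aldehyde through a six-membered chair transition state, and the C2-symmetric bis-sulfonamide controller directs the allyl group to the Si face, which sets C8 as S under reagent control.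

Step 7
Reactants: 10 (3S,4S)-6-bromo-3-[(2S)-oxiran-2-yl]-2-(trimethylsilyl)hepta-1,6-dien-4-ol
Product: 11 [(3S,4S)-6-bromo-4-(4-methoxybenzyloxy)-3-[(2S)-oxiran-2-yl]hepta-1,6-dien-2-yl]trimethylsilane
Conditions: NaH, 4-methoxybenzyl bromide, Bu4NI (cat.), THF/DMF, 0 °C
Reagents that add atoms: 4-methoxybenzyl bromide, COc1ccc(CBr)cc1
Why: Williamson etherification of the C8 alkoxide gives an ether that survives the organolithium of step 9 and is removed oxidatively in step 15; no stereocentre is involved.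

Step 8
Reactants: 11 [(3S,4S)-6-bromo-4-(4-methoxybenzyloxy)-3-[(2S)-oxiran-2-yl]hepta-1,6-dien-2-yl]trimethylsilane
Product: 12 (2S)-2-[(3S,4S)-6-bromo-2-iodo-4-(4-methoxybenzyloxy)hepta-1,6-dien-3-yl]oxirane
Conditions: N-iodosuccinimide, MeCN/ClCH2CN (4:1), 0 → 23 °C
Reagents that add atoms: N-iodosuccinimide, O=C1CCC(=O)N1I
Why: Iododesilylation: electrophilic iodine attacks the silicon-bearing alkene carbon (β-silyl cation) and loss of silicon gives the 2-iodoalkene, while the less electron-rich 2-bromoalkene and the epoxide should not react.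

Step 9
Reactants: 12 (2S)-2-[(3S,4S)-6-bromo-2-iodo-4-(4-methoxybenzyloxy)hepta-1,6-dien-3-yl]oxirane
Product: 15 (4S,5R)-4-[(1S)-3-bromo-1-(4-methoxybenzyloxy)but-3-en-1-yl]-5-(hydroxymethyl)-3-methylideneoxolan-2-one, via alkenyllithium 13 (not isolated), via lithium carboxylate 14 (not isolated)
Conditions: n-BuLi (1.05 equiv), Et2O, −78 °C; CO2 (g), −78 → 0 °C; then AcOH, 23 °C
Reagents that add atoms: carbon dioxide, O=C=O (n-butyllithium, [Li]CCCC, puts lithium into 13 and 14 only)
Why: Iodine–lithium exchange at C11 gives alkenyllithium 13, which adds to CO2 and forms the C11–C12 bond of carboxylate 14; on acidification the carboxyl oxygen opens the terminal epoxide at C6 and forms the O–C6 bond. The closest known reactions are the carboxylation of alkenyllithiums to 2-substituted acrylic acids and the lactonisation of γ,δ-epoxy acids. Ring B closes in the 5-exo-tet mode (attack at the proximal epoxide carbon C6, the breaking C–O bond lying outside the new ring), which is preferred over 6-endo attack at C5. The only new stereocentre, C6, is set by stereospecific inversion of the (S)-epoxide carbon, which places C5 trans to C8 on the lactone and gives 6R. The step needs chemoselective exchange of the iodide in the presence of the C10 bromide, secured by the much faster exchange of alkenyl iodides with n-BuLi at −78 °C, and regioselective 5-exo opening, secured by the tether length and the more substituted epoxide carbon. C7 and C8 are not touched.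

Step 10
Reactants: 15 (4S,5R)-4-[(1S)-3-bromo-1-(4-methoxybenzyloxy)but-3-en-1-yl]-5-(hydroxymethyl)-3-methylideneoxolan-2-one
Product: 16 (2R,3S)-3-[(1S)-3-bromo-1-(4-methoxybenzyloxy)but-3-en-1-yl]-4-methylidene-5-oxooxolane-2-carbaldehyde
Conditions: Dess–Martin periodinane, NaHCO3, CH2Cl2, 0 → 23 °C
Reagents that add atoms: none
Why: Dess–Martin oxidation of the primary alcohol under buffered, non-basic conditions gives the aldehyde without epimerisation at C6; the crude aldehyde is used at once.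

Step 11
Reactants: 17 pent-3-yn-1-ol
Product: 18 tert-butyldimethyl(pent-3-yn-1-yloxy)silane
Conditions: TBSCl, imidazole, DMF, 23 °C
Reagents that add atoms: tert-butyldimethylsilyl chloride, CC(C)(C)[Si](C)(C)Cl
Why: Standard silylation of the primary alcohol, with imidazole as base and nucleophilic catalyst.

Step 12
Reactants: 18 tert-butyldimethyl(pent-3-yn-1-yloxy)silane
Product: 20 tert-butyl[(3E)-4-iodopent-3-en-1-yloxy]dimethylsilane, via alkenylzirconocene 19 (not isolated)
Conditions: Cp2Zr(H)Cl (1.5 equiv), THF, 50 °C; then I2, 0 °C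
Reagents that add atoms: iodine, II (Cp2Zr(H)Cl, [H][Zr](Cl)(C1C=CC=C1)C1C=CC=C1, puts zirconium into 19 only)
Why: Hydrozirconation is a syn addition that, with excess reagent and warming, places zirconium on the less hindered methyl-bearing alkyne carbon, and iodinolysis of the C–Zr bond with retention gives the (E)-2-iodoalkene.

Step 13
Reactants: 16 (2R,3S)-3-[(1S)-3-bromo-1-(4-methoxybenzyloxy)but-3-en-1-yl]-4-methylidene-5-oxooxolane-2-carbaldehyde; 20 tert-butyl[(3E)-4-iodopent-3-en-1-yloxy]dimethylsilane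
Product: 21 (4S,5R)-4-[(1S)-3-bromo-1-(4-methoxybenzyloxy)but-3-en-1-yl]-5-[(1S,2E)-5-(tert-butyldimethylsilyloxy)-1-hydroxy-2-methylpent-2-en-1-yl]-3-methylideneoxolan-2-one
Conditions: 20 (2 equiv), CrCl2 (4 equiv), NiCl2 (0.5 mol%), DMSO, 23 °C; then H2O
Reagents that add atoms: none
Why: Nozaki–Hiyama–Kishi coupling: zerovalent nickel inserts into the alkenyl iodide (faster than into the alkenyl bromide of 16), the alkenyl group passes to trivalent chromium and adds only to the aldehyde, and polar Felkin–Anh attack anti to the C6–O bond should set C5 as S (5,6-anti).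

Step 14
Reactants: 21 (4S,5R)-4-[(1S)-3-bromo-1-(4-methoxybenzyloxy)but-3-en-1-yl]-5-[(1S,2E)-5-(tert-butyldimethylsilyloxy)-1-hydroxy-2-methylpent-2-en-1-yl]-3-methylideneoxolan-2-one
Product: 22 (1S,2E)-1-[(2R,3S)-3-[(1S)-3-bromo-1-(4-methoxybenzyloxy)but-3-en-1-yl]-4-methylidene-5-oxooxolan-2-yl]-5-(tert-butyldimethylsilyloxy)-2-methylpent-2-en-1-yl acetate
Conditions: Ac2O, pyridine, DMAP (cat.), CH2Cl2, 0 °C
Reagents that add atoms: acetic anhydride, CC(=O)OC(C)=O
Why: Acylation of the secondary allylic alcohol under nucleophilic catalysis installs the C5 acetate with retention (acyl–oxygen bond formation).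

Step 15
Reactants: 22 (1S,2E)-1-[(2R,3S)-3-[(1S)-3-bromo-1-(4-methoxybenzyloxy)but-3-en-1-yl]-4-methylidene-5-oxooxolan-2-yl]-5-(tert-butyldimethylsilyloxy)-2-methylpent-2-en-1-yl acetate
Product: 23 (1S,2E)-1-[(2R,3S)-3-[(1S)-3-bromo-1-hydroxybut-3-en-1-yl]-4-methylidene-5-oxooxolan-2-yl]-5-(tert-butyldimethylsilyloxy)-2-methylpent-2-en-1-yl acetate
Conditions: DDQ, CH2Cl2/pH 7 buffer (10:1), 0 °C
Reagents that add atoms: none
Why: Oxidative cleavage of the electron-rich benzyl ether (hydride abstraction by DDQ, hydrolysis of the oxocarbenium ion) frees the C8 hydroxyl and leaves the silyl ether, the esters and the alkenes intact.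

Step 16
Reactants: 23 (1S,2E)-1-[(2R,3S)-3-[(1S)-3-bromo-1-hydroxybut-3-en-1-yl]-4-methylidene-5-oxooxolan-2-yl]-5-(tert-butyldimethylsilyloxy)-2-methylpent-2-en-1-yl acetate
Product: 24 (1S)-1-[(2R,3S)-2-[(1S,2E)-1-acetoxy-5-(tert-butyldimethylsilyloxy)-2-methylpent-2-en-1-yl]-4-methylidene-5-oxooxolan-3-yl]-3-bromobut-3-en-1-yl (2Z)-2-methylbut-2-enoate
Conditions: angelic acid, 2,4,6-trichlorobenzoyl chloride, Et3N, toluene, 23 °C; then 23, 80 °C
Reagents that add atoms: angelic acid [(2Z)-2-methylbut-2-enoic acid], C/C=C(/C)C(=O)O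
Why: Yamaguchi esterification through the preformed mixed anhydride, run without a nucleophilic catalyst so that the angelate should not isomerise to the tiglate; C8 keeps its configuration (acyl–oxygen bond formation).

Step 17
Reactants: 24 (1S)-1-[(2R,3S)-2-[(1S,2E)-1-acetoxy-5-(tert-butyldimethylsilyloxy)-2-methylpent-2-en-1-yl]-4-methylidene-5-oxooxolan-3-yl]-3-bromobut-3-en-1-yl (2Z)-2-methylbut-2-enoate
Product: 25 (1S)-1-[(2R,3S)-2-[(1S,2E)-1-acetoxy-5-hydroxy-2-methylpent-2-en-1-yl]-4-methylidene-5-oxooxolan-3-yl]-3-bromobut-3-en-1-yl (2Z)-2-methylbut-2-enoate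
Conditions: HF·pyridine, pyridine, THF, 0 → 23 °C
Reagents that add atoms: none
Why: Fluoride-mediated desilylation cleaves the Si–O bond of the primary silyl ether under buffered conditions that leave the three esters and the acrylate intact.

Step 18
Reactants: 25 (1S)-1-[(2R,3S)-2-[(1S,2E)-1-acetoxy-5-hydroxy-2-methylpent-2-en-1-yl]-4-methylidene-5-oxooxolan-3-yl]-3-bromobut-3-en-1-yl (2Z)-2-methylbut-2-enoate
Product: 26 (1S)-1-[(2R,3S)-2-[(1S,2E)-1-acetoxy-2-methyl-5-oxopent-2-en-1-yl]-4-methylidene-5-oxooxolan-3-yl]-3-bromobut-3-en-1-yl (2Z)-2-methylbut-2-enoate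
Conditions: Dess–Martin periodinane, NaHCO3, CH2Cl2, 0 °C
Reagents that add atoms: none
Why: Dess–Martin oxidation gives the β,γ-unsaturated aldehyde without base, so the C3=C4 bond should not move into conjugation; the crude aldehyde is used at once.

Step 19
Reactants: 26 (1S)-1-[(2R,3S)-2-[(1S,2E)-1-acetoxy-2-methyl-5-oxopent-2-en-1-yl]-4-methylidene-5-oxooxolan-3-yl]-3-bromobut-3-en-1-yl (2Z)-2-methylbut-2-enoate
Product: 27 CNP0115054.1, (1S,3E,5S,6R,7S,8S)-5-acetoxy-1-hydroxy-8-[(2Z)-2-methylbut-2-enoyloxy]germacra-3,10(14),11(13)-trien-12,6-olide (numbering as defined above)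
Conditions: CrCl2 (10 equiv), NiCl2 (2 mol%), DMSO (0.002 M), 23 → 50 °C; then H2O
Reagents that add atoms: none
Why: Intramolecular Nozaki–Hiyama–Kishi reaction: zerovalent nickel inserts into the 2-bromoalkene, the alkenylchromium adds to the C1 aldehyde under high dilution and closes the ten-membered ring A with its exocyclic-methylene carbinol, the esters being inert; the trans-lactone and the E-alkene fold the chain so that addition from the outside of the forming ring should give the 1S alcohol.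

Compound list
1 | diethyl (2S,3S)-oxirane-2,3-dicarboxylate | CCOC(=O)[C@H]1O[C@@H]1C(=O)OCC | starting material
2 | diethyl (2S,3R)-2-hydroxy-3-[1-(trimethylsilyl)ethenyl]butanedioate | CCOC(=O)[C@@H]([C@H](O)C(=O)OCC)C(=C)[Si](C)(C)C | intermediate
3 | ethyl (2R,3S)-3,4-dihydroxy-2-[1-(trimethylsilyl)ethenyl]butanoate | CCOC(=O)[C@@H]([C@H](O)CO)C(=C)[Si](C)(C)C | intermediate
4 | ethyl (2R,3S)-3-hydroxy-4-(tosyloxy)-2-[1-(trimethylsilyl)ethenyl]butanoate | CCOC(=O)[C@@H]([C@H](O)COS(=O)(=O)c1ccc(C)cc1)C(=C)[Si](C)(C)C | intermediate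
5 | ethyl (2R)-2-[(2S)-oxiran-2-yl]-3-(trimethylsilyl)but-3-enoate | CCOC(=O)[C@@H]([C@H]1CO1)C(=C)[Si](C)(C)C | intermediate
6 | (2R)-2-[(2S)-oxiran-2-yl]-3-(trimethylsilyl)but-3-enal | O=C[C@@H]([C@H]1CO1)C(=C)[Si](C)(C)C | intermediate
7 | 2,3-dibromoprop-1-ene | C=C(Br)CBr | starting material
8 | tributyl(2-bromoprop-2-en-1-yl)stannane | C=C(Br)C[Sn](CCCC)(CCCC)CCCC | intermediate
9 | (4S,5S)-2-(2-bromoprop-2-en-1-yl)-4,5-diphenyl-1,3-ditosyl-1,3,2-diazaborolidine | C=C(Br)CB1N(S(=O)(=O)c2ccc(C)cc2)[C@@H](c2ccccc2)[C@H](c2ccccc2)N1S(=O)(=O)c1ccc(C)cc1 | intermediate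
10 | (3S,4S)-6-bromo-3-[(2S)-oxiran-2-yl]-2-(trimethylsilyl)hepta-1,6-dien-4-ol | C=C([Si](C)(C)C)[C@H]([C@H]1CO1)[C@@H](O)CC(Br)=C | intermediate
11 | [(3S,4S)-6-bromo-4-(4-methoxybenzyloxy)-3-[(2S)-oxiran-2-yl]hepta-1,6-dien-2-yl]trimethylsilane | C=C([Si](C)(C)C)[C@H]([C@H]1CO1)[C@@H](OCc1ccc(OC)cc1)CC(Br)=C | intermediate
12 | (2S)-2-[(3S,4S)-6-bromo-2-iodo-4-(4-methoxybenzyloxy)hepta-1,6-dien-3-yl]oxirane | C=C(I)[C@H]([C@H]1CO1)[C@@H](OCc1ccc(OC)cc1)CC(Br)=C | intermediate
13 | [(3S,4S)-6-bromo-4-(4-methoxybenzyloxy)-3-[(2S)-oxiran-2-yl]hepta-1,6-dien-2-yl]lithium | C=C([Li])[C@H]([C@H]1CO1)[C@@H](OCc1ccc(OC)cc1)CC(Br)=C | intermediate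
14 | lithium (3S,4S)-6-bromo-4-(4-methoxybenzyloxy)-2-methylidene-3-[(2S)-oxiran-2-yl]hept-6-enoate | C=C(C(=O)[O-])[C@H]([C@H]1CO1)[C@@H](OCc1ccc(OC)cc1)CC(Br)=C.[Li+] | intermediate
15 | (4S,5R)-4-[(1S)-3-bromo-1-(4-methoxybenzyloxy)but-3-en-1-yl]-5-(hydroxymethyl)-3-methylideneoxolan-2-one | C=C1C(=O)O[C@@H](CO)[C@@H]1[C@@H](OCc1ccc(OC)cc1)CC(Br)=C | intermediate
16 | (2R,3S)-3-[(1S)-3-bromo-1-(4-methoxybenzyloxy)but-3-en-1-yl]-4-methylidene-5-oxooxolane-2-carbaldehyde | C=C1C(=O)O[C@@H](C=O)[C@@H]1[C@@H](OCc1ccc(OC)cc1)CC(Br)=C | intermediate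
17 | pent-3-yn-1-ol | CC#CCCO | starting material
18 | tert-butyldimethyl(pent-3-yn-1-yloxy)silane | CC#CCCO[Si](C)(C)C(C)(C)C | intermediate
19 | chlorobis(cyclopentadienyl)[(2E)-5-(tert-butyldimethylsilyloxy)pent-2-en-2-yl]zirconium | C/C(=C\CCO[Si](C)(C)C(C)(C)C)[Zr](Cl)(C1C=CC=C1)C1C=CC=C1 | intermediate
20 | tert-butyl[(3E)-4-iodopent-3-en-1-yloxy]dimethylsilane | C/C(I)=C\CCO[Si](C)(C)C(C)(C)C | intermediate
21 | (4S,5R)-4-[(1S)-3-bromo-1-(4-methoxybenzyloxy)but-3-en-1-yl]-5-[(1S,2E)-5-(tert-butyldimethylsilyloxy)-1-hydroxy-2-methylpent-2-en-1-yl]-3-methylideneoxolan-2-one | C=C1C(=O)O[C@@H]([C@@H](O)/C(C)=C/CCO[Si](C)(C)C(C)(C)C)[C@@H]1[C@@H](OCc1ccc(OC)cc1)CC(Br)=C | intermediate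
22 | (1S,2E)-1-[(2R,3S)-3-[(1S)-3-bromo-1-(4-methoxybenzyloxy)but-3-en-1-yl]-4-methylidene-5-oxooxolan-2-yl]-5-(tert-butyldimethylsilyloxy)-2-methylpent-2-en-1-yl acetate | C=C1C(=O)O[C@@H]([C@@H](OC(C)=O)/C(C)=C/CCO[Si](C)(C)C(C)(C)C)[C@@H]1[C@@H](OCc1ccc(OC)cc1)CC(Br)=C | intermediate
23 | (1S,2E)-1-[(2R,3S)-3-[(1S)-3-bromo-1-hydroxybut-3-en-1-yl]-4-methylidene-5-oxooxolan-2-yl]-5-(tert-butyldimethylsilyloxy)-2-methylpent-2-en-1-yl acetate | C=C1C(=O)O[C@@H]([C@@H](OC(C)=O)/C(C)=C/CCO[Si](C)(C)C(C)(C)C)[C@@H]1[C@@H](O)CC(Br)=C | intermediate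
24 | (1S)-1-[(2R,3S)-2-[(1S,2E)-1-acetoxy-5-(tert-butyldimethylsilyloxy)-2-methylpent-2-en-1-yl]-4-methylidene-5-oxooxolan-3-yl]-3-bromobut-3-en-1-yl (2Z)-2-methylbut-2-enoate | C=C1C(=O)O[C@@H]([C@@H](OC(C)=O)/C(C)=C/CCO[Si](C)(C)C(C)(C)C)[C@@H]1[C@@H](OC(=O)/C(C)=C\C)CC(Br)=C | intermediate
25 | (1S)-1-[(2R,3S)-2-[(1S,2E)-1-acetoxy-5-hydroxy-2-methylpent-2-en-1-yl]-4-methylidene-5-oxooxolan-3-yl]-3-bromobut-3-en-1-yl (2Z)-2-methylbut-2-enoate | C=C1C(=O)O[C@@H]([C@@H](OC(C)=O)/C(C)=C/CCO)[C@@H]1[C@@H](OC(=O)/C(C)=C\C)CC(Br)=C | intermediate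
26 | (1S)-1-[(2R,3S)-2-[(1S,2E)-1-acetoxy-2-methyl-5-oxopent-2-en-1-yl]-4-methylidene-5-oxooxolan-3-yl]-3-bromobut-3-en-1-yl (2Z)-2-methylbut-2-enoate | C=C1C(=O)O[C@@H]([C@@H](OC(C)=O)/C(C)=C/CC=O)[C@@H]1[C@@H](OC(=O)/C(C)=C\C)CC(Br)=C | intermediate
27 | CNP0115054.1, (1S,3E,5S,6R,7S,8S)-5-acetoxy-1-hydroxy-8-[(2Z)-2-methylbut-2-enoyloxy]germacra-3,10(14),11(13)-trien-12,6-olide | C=C1C(=O)O[C@@H]2[C@@H]1[C@@H](OC(=O)/C(C)=C\C)CC(=C)[C@@H](O)C/C=C(\C)[C@@H]2OC(C)=O | target

Total step count: 19. Longest linear sequence: 16 steps (steps 1–4, 6–10 and 13–19).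

Steps most likely to fail

Step 19. The ring-closing addition may not discriminate the two faces of the C1 aldehyde, because the selectivity rests only on the folding of the open chain. The fallback sets the C1 centre by reagent-controlled ketone reduction instead of by the C–C bond formation. It sets out from 26: the ring is closed as in step 19 without regard to C1, and the mixture of 27 and its C1-epimeric alcohol F4 is oxidised (Dess–Martin periodinane, NaHCO3, CH2Cl2) to the ten-membered α-methylene ketone F5. Reduction of F5 with (R)-2-methyl-CBS-oxazaborolidine and catecholborane (toluene, −78 °C), the alkenyl group acting as the large substituent, should then deliver hydride to the face that gives 1S, and the route is rejoined at 27.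

Step 9. Bromine–lithium exchange at C10 may compete with the iodine–lithium exchange, or organolithium species may attack the epoxide before carbon dioxide is added. The fallback keeps carbon dioxide as the source of the O–C(=O) unit but avoids organolithiums. It sets out from 12: Miyaura borylation (B2pin2, PdCl2(PPh3)2, PPh3, KOPh, toluene, 50 °C, the iodide reacting before the bromide) gives the alkenylboronate F1. Copper-catalysed carboxylation of F1 (chloro[1,3-bis(2,6-diisopropylphenyl)imidazol-2-ylidene]copper, KOt-Bu, CO2 1 atm, THF, 70 °C) gives the potassium carboxylate F2, and AcOH then closes the lactone by the same 5-exo epoxide opening, which rejoins the route at 15.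

Step 13. Nickel may also insert into the 2-bromoalkene of 16, after which the alkenylchromium would close a six-membered ring onto its own aldehyde; Felkin control may also be eroded. The fallback uses neither nickel nor chromium. It sets out from the alkenylzirconocene 19 (made from 18 as in step 12): transmetalation with Me2Zn (toluene, −65 °C) gives the alkenyl(methyl)zinc F3, which adds to aldehyde 16 at 0 °C and rejoins the route at 21; the alkenyl bromide is inert to zirconium and zinc.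

Further compounds
F1 | step 9 | 2-[(3S,4S)-6-bromo-4-(4-methoxybenzyloxy)-3-[(2S)-oxiran-2-yl]hepta-1,6-dien-2-yl]-4,4,5,5-tetramethyl-1,3,2-dioxaborolane | C=C(B1OC(C)(C)C(C)(C)O1)[C@H]([C@H]1CO1)[C@@H](OCc1ccc(OC)cc1)CC(Br)=C
F2 | step 9 | potassium (3S,4S)-6-bromo-4-(4-methoxybenzyloxy)-2-methylidene-3-[(2S)-oxiran-2-yl]hept-6-enoate | C=C(C(=O)[O-])[C@H]([C@H]1CO1)[C@@H](OCc1ccc(OC)cc1)CC(Br)=C.[K+]
F3 | step 13 | [(2E)-5-(tert-butyldimethylsilyloxy)pent-2-en-2-yl](methyl)zinc | C/C(=C\CCO[Si](C)(C)C(C)(C)C)[Zn]C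
F4 | step 19 | C1 epimer of 27, the (1R)-alcohol | C=C1C(=O)O[C@@H]2[C@@H]1[C@@H](OC(=O)/C(C)=C\C)CC(=C)[C@H](O)C/C=C(\C)[C@@H]2OC(C)=O
F5 | step 19 | 1-oxo analogue of 27, the ten-membered α-methylene ketone | C=C1C(=O)O[C@@H]2[C@@H]1[C@@H](OC(=O)/C(C)=C\C)CC(=C)C(=O)C/C=C(\C)[C@@H]2OC(C)=O
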